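At 3.0 min the flask must have 90 % of its electrophile reacted, and I want the nucleophile that does this.

| setting | epsilon | theta | flask |
|---|---|---|---|
| electrophile | 20 mM | 20 mM | 20 mM |
| nucleophile | 120 mM | 270 mM |  |
| gas | 12 mM (held) | 12 mM (held) | 12 mM (held) |
| remark | run made earlier | run made earlier |  |
| time |  |  | 3.0 min |

- epsilon (time / min: target / %): 0.667: 28.8; 1.33: 46.9; 2.00: 59.0; 2.50: 64.6
- theta (time / min: target / %): 0.200: 22.1; 0.417: 39.2; 1.00: 67.5; 2.50: 89.7

(each reading ± 0.3 percentage points)

1. the concentration of nucleophile at which the part of the electrophile that has reacted at 3.0 min is just 90 %, in mM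

- the amount of nucleophile is what is sought; it is there from the start
- at the start none of the gas is in solution

The first theta reading, with the nucleophile still near its charge, gives a rate constant:

k = 0.00462 mM⁻¹ min⁻¹

Reaching 90 % takes 2.30 e-foldings of the electrophile. I fold the givens into one number:

E = 2.30 / (k · [electrophile] · t) = 8.30

E is the equivalents of nucleophile called for, if the nucleophile stays at its charge: the pseudo-first-order case. It reads [nucleophile] = 166 mM.

Is one number enough? No. At 2.50 min the e-foldings read from target are 0.748 of k[nucleophile]t in epsilon and 0.728 in theta, less than one. Dividing by theta's figure gives 228 mM. But that treats target as the whole of the reacted electrophile. If some lies elsewhere, target understates what is asked. I can't split target from the rest, so I commit to the mean of 166 mM and 228 mM, 197 mM.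

The forecast gives 240 mM, higher than my figure: “The yields fit a reaction first order in both electrophile and nucleophile”.

The flask gives 181 mM.

    nucleophile + acid set free ⇌ protonated nucleophile, settled at all times (K = 2400 M⁻¹)
    electrophile + nucleophile → acid set free + target (k = 0.0770 M⁻¹ s⁻¹)
    gas ⇌ free base, rate k3*(csat - [free base]) (kL = 0.00870 s⁻¹)
    electrophile + target → side product (k = 0.0570 M⁻¹ s⁻¹)
    electrophile → decomposition product (k = 2.00 × 10⁻⁶ s⁻¹)
    acid set free + free base ⇌ salt of the base (K = 92.0 M⁻¹, k = 12.0 M⁻¹ s⁻¹)

In this flask the half-life of the nucleophile by its conversion with the electrophile is 13 min at 0.718 min, longer than the 3.0 min allowed. The flask takes 9.07 equivalents against my E of 8.30, a ratio of 0.915. At 3.00 min the share of the charged nucleophile still free is 81.0 %.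

The runs were computed with constants of no real substance, noise included.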